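All runs are calculated on assumed constants.

**One step.** I first supposed a one-step world, in which the left-handed substrate falls by one first-order clock and the right-handed substrate stands still. I began there, with these flasks and runs.

| setting | zeta | beta | midnight | dawn |
|---|---|---|---|---|
| left-handed substrate | 0.052 M | 0.15 M | 0.077 M | 0.077 M |
| right-handed substrate | 0.052 M | 0.15 M | 0.077 M | 0.077 M |
| partner | 0.0924 M | 0.0924 M | 0.0924 M | 0.0300 M |
| free catalyst | 2.9 mM | 2.9 mM | 2.9 mM | 2.9 mM |
| added ligand | 3.2 mM | 3.2 mM | 3.2 mM | 3.2 mM |
| remark | run made earlier | run made earlier |  |  |
| time |  |  | 40 h | 40 h |

| run | time / h | right-handed substrate / % | left-handed substrate / % | left-handed product / % |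
|---|---|---|---|---|
| zeta | 1.50 | 50.7 | 46.0 | 2.4 |
| zeta | 3.00 | 46.9 | 45.5 | 4.5 |
| zeta | 5.00 | 47.2 | 44.2 | 7.1 |
| zeta | 6.00 | 48.5 | 41.8 | 9.7 |
| zeta | 8.00 | 45.7 | 39.3 | 9.6 |
| beta | 0.667 | 48.9 | 46.7 | 0.8 |
| beta | 2.00 | 50.4 | 47.0 | 2.2 |
| beta | 4.00 | 48.3 | 44.4 | 5.5 |
| beta | 6.00 | 47.5 | 43.7 | 8.4 |
| beta | 8.00 | 46.0 | 40.8 | 9.1 |

(scatter of a reading: 1 percentage point)

- free catalyst is single-handed; left-handed substrate and right-handed substrate are mirror images of each other, charged as a racemate, each of them at the stated concentration
- an excess is the difference of the two amounts in percent of their sum
- an excess is below zero if the other one leads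

- the winner by excess of right-handed substrate over left-handed substrate among what is left of the two; "neither" if no more than 2 percentage points parts them (midnight / dawn / neither)
- excess of right-handed substrate over left-handed substrate among what is left of the two at the end, midnight
- excess of right-handed substrate over left-handed substrate among what is left of the two at the end, dawn

**First clock.** Pooling the last readings of zeta and beta, I read a constant k of 0.0278 /h for the left-handed substrate. Over 40 h that clock left 32.9% of its charge, which alone gave an excess of 50.5%.

**Second step.** The right-handed substrate fell too, more slowly. I took both losses to pass through the same catalyst and partner, so that these cancel in a ratio. That ratio is the selectivity factor s, the logarithm of the fraction of left-handed substrate left over that of the fraction of right-handed substrate left. The same readings gave s = 2.56, a reading under a scatter of 1 percentage point. With it, my reckoning for midnight kept 64.8% of the right-handed substrate, and my midnight excess fell to 32.6%.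

**Partner added.** I let each substrate lost take one partner. By my reckoning midnight then asked for 0.0787 M, less than its c(partner) of 0.0924 M, so my number for it stood. Dawn's 0.0300 M was less than that same reckoned demand, so in my reckoning partner was the limiting reagent in dawn. Supposing it used up, and shared roughly s to one between the two substrates, I reckoned an excess of 10.6% for dawn.

**The forecast.** It held that “the reaction is about first order in substrate” and named midnight, with 33.6% for midnight and 10.6% for dawn. Its midnight figure lay 1.00 point from mine.

**The result.** Midnight gave 18.8% and dawn 5.92%, so midnight led. Midnight kept 57% of its left-handed substrate, more than my clock's 32.9%, and dawn kept 43% of its partner.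

    free catalyst → spent catalyst (k = 0.0700 /h)
    partner + free catalyst + right-handed substrate → free catalyst + right-handed product (k = 100 /M²/h)
    partner + free catalyst + left-handed substrate → free catalyst + left-handed product (k = 300 /M²/h)
    free catalyst + added ligand ⇌ idle complex, settled at all times (K = 550 /M)

**Same ratio.** From midnight's 57%, s gave 80.1% of right-handed substrate and an excess of 17.2%, and the flask held 83%. A neighbour, dawn with 0.12 M of partner, kept 47% of its left-handed substrate. There s gave 74.6% and an excess of 22.7%. That flask held 78% of its right-handed substrate, at an excess of 24.5%.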